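Reciprocal seconds were my unit: I put each way out of the intermediate on that one scale.

the same everywhere: first nucleophile 1.00 mM; time 12 min
- Monday's: substrate 0.50 mM; second nucleophile 0.550 mM; everything together at the start
- Sunday's: substrate 0.50 mM (fed, over 8.0 min); second nucleophile 0.550 mM; all else is in the flask from the start; the feed brings no volume worth counting
- Wednesday's: substrate 0.50 mM (in portions, 2, over 8.0 min); second nucleophile 0.550 mM; first portion at the start, last at 8.0 min
- Tuesday's: substrate 0.50 mM; second nucleophile 0.550 mM (fed, over 8.0 min); all else is in the flask from the start; the feed brings no volume worth counting

    intermediate → solvolysis product (k1 = 15 s⁻¹)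
    substrate → intermediate (k2 = 0.036 s⁻¹)
    first nucleophile + intermediate → target (k3 = 15000 M⁻¹ s⁻¹)
    intermediate → side product (k4 = 0.017 s⁻¹)
    2 first nucleophile → homo dimer (k5 = 6.6 M⁻¹ s⁻¹)
    first nucleophile + target → over-reaction product (k6 = 8.5 M⁻¹ s⁻¹)
    second nucleophile + intermediate → other capture product (k7 = 16000 M⁻¹ s⁻¹)

- a doubled species enters its step squared and goes two at a time
- run time (Monday's): 12 min

- the flask that comes out highest in share of target in target plus other capture product, or "all alike" when all lie within 1.5 percentage points (Monday's / Sunday's / Wednesday's / Tuesday's / all alike)
- share of target in target plus other capture product at the end, Monday's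
- share of target in target plus other capture product at the end, Sunday's
- share of target in target plus other capture product at the end, Wednesday's
- share of target in target plus other capture product at the end, Tuesday's

At full charge, the capture constant times the second nucleophile gave 8.80 s⁻¹, and I called this p, the pull of the second nucleophile on the intermediate. That concentration makes capture pseudo-first-order in the intermediate. My rule was that the intermediate divides in proportion to its pulls.

In the first instants of Monday's, the substrate had a lifetime of 27.8 s. The intermediate faced solvolysis at 15 s⁻¹, the first nucleophile at 15.0 s⁻¹ and p, while the side step was far slower. So it lived 0.0258 s, far shorter than the substrate, and I treated it as a trace at quasi-steady state, with the material resting in the substrate. Capture then split 63.0% towards target.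

The middle belonged to the first nucleophile. Homo dimer formation alone halves its charge in 1.26 min, which is shorter than the slow dose. So at mid-dose on Sunday's, I reckoned 0.240 mM of it by that step alone. Its pull was then 3.60 s⁻¹ against p, and Sunday's capture split only 29.0% towards target.

Tuesday's turned p down. Its dose took 17 substrate lifetimes, so one lifetime in, the pull was 0.509 s⁻¹. With the first nucleophile taken as charged, I reckoned that 1.67% of the substrate went to other capture product.

Towards the end, target is eaten. Its half-life by over-reaction, as charged on Monday's, is 1.4 min, shorter than the run, so I expected each final share below its capture split. I ranked Tuesday's first, then Monday's, then Wednesday's, with Sunday's last.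

The forecast gave 28% for Monday's, 21% for Sunday's, 21% for Wednesday's and 84% for Tuesday's, and named Tuesday's, saying “so very little other capture product forms”. The simulation gave 30.6%, 20.6%, 22.0% and 87.5% in that order, so Tuesday's came highest.

Tuesday's dose took 17 substrate lifetimes, and that flask ended with 2.00% of other capture product against my 1.67%, with 98% of its second nucleophile unbound. On Sunday's, solvolysis used intermediate 2.0 times as fast as second-nucleophile capture at 4.46 min, while the solvolysis constant over p at full charge gives 1.70. The neighbour of Sunday's charged with 1.4 mM has p scaled to 22.4 s⁻¹, or 1.49 captures per solvolysis, and it ended with 1.35 of other capture product per solvolysis product.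

The constants used here were chosen freely.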